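**Plan**

Positions follow eremophilane numbering (ring A = C1–C5 and C10, ring B = C5–C10; C14 on C5, C15 on C4, C11–C13 on C7).
Retrosynthesis: the C3 dienoate, the C12 acetate and the C7–C11 bond are cut first; the C3–O/C1=C2 unit is then traced back to a C2=C3 alkene.
In the resulting 2,9-dien-8-one, C8=O, the C10–C1 bond β,γ to it and the ring A alkene C2=C3 make up a δ,ε-unsaturated ketone. This is the product pattern of an oxy-Cope shift of the 1,5-diene C1=C2–C3–C8(O)–C9=C10, so C1–C10 is cut and a C3–C8 bond absent from the target is added, giving a bicyclo[2.2.2]octenol.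
The cage is cut at C4–C5 and C3–C8 (Diels–Alder) into a 1-silyloxy-4-methylcyclohexa-1,3-diene (ring B, from 4-methylanisole) and furan-2(5H)-one.
Forward: ring B, the cage, lactone to C3-vinyl and C4-methyl, ring A by the anionic oxy-Cope step, C9=C10, C3–O, a C7 ketone beside a C8 ketal, C7–C11, acetate, dienoate (from (R)-2-methylbutanoic acid).
Stereochemistry: C4 and C5 from the catalyst-controlled endo Diels–Alder reaction; C3 from epoxidation anti to both methyls; C7 from addition to the C7 ketone anti to the axial C5 methyl; C6′ from the chiral pool.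

Key step: step 9

Assumption: the oxazaborolidinium ion made from the (R)-prolinol-derived oxazaborolidine is taken to expose the lactone face that leads to 6; if the opposite sense is found, the (S)-enantiomer is used with no other change.

**Step 1**
Reactants: 1 4-methylanisole
Product: 3 4-methylcyclohex-3-en-1-one, via 1-methoxy-4-methylcyclohexa-1,4-diene 2 (not isolated)
Conditions: Li, NH3 (l), t-BuOH, THF, −33 °C; then oxalic acid (cat.), THF/H2O, rt
Reagents that add atoms: water (O)
Why: Birch reduction of the anisole gives the 1,4-diene with the enol ether intact, and mild acid hydrolysis of that enol ether should release the β,γ-unsaturated ketone without moving the C=C into conjugation.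

**Step 2**
Reactants: 3 4-methylcyclohex-3-en-1-one
Product: 4 tert-butyl(dimethyl)[(4-methylcyclohexa-1,3-dien-1-yl)oxy]silane
Conditions: TBSOTf, Et3N, CH2Cl2, 0 °C
Reagents that add atoms: tert-butyldimethylsilyl trifluoromethanesulfonate (CC(C)(C)[Si](C)(C)OS(=O)(=O)C(F)(F)F)
Why: Soft enolisation removes the proton that is both α to the carbonyl and allylic, so the conjugated silyl dienol ether with the silyloxy group (future C8) and the methyl group (future C5) on the two diene termini should form.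

**Step 3**
Reactants: 4 silyloxy diene; 5 furan-2(5H)-one
Product: 6 (3aR,4R,7R,7aS)-7-{[tert-butyl(dimethyl)silyl]oxy}-4-methyl-3a,4,7,7a-tetrahydro-4,7-ethano-2-benzofuran-1(3H)-one (endo lactone)
Conditions: (R)-1-(2-methylphenyl)-3,3-diphenyltetrahydro-1H,3H-pyrrolo[1,2-c][1,3,2]oxazaborole (20 mol %) protonated with HN(SO2CF3)2 (18 mol %), CH2Cl2, −78 → −40 °C
Reagents that add atoms: none
Why: Lewis-acid-catalysed Diels–Alder reaction in which the silyloxy group makes C5 the nucleophilic terminus, so C5 bonds to the lactone β-carbon (C4–C5) and C8 to the α-carbon (C3–C8); the endo transition state places both lactone carbons syn to the C9=C10 bridge, and the chiral oxazaborolidinium ion on the lactone carbonyl selects the diene face, fixing C4 and C5.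

**Step 4**
Reactants: 6 endo lactone
Product: 7 (1RS,3aR,4R,7R,7aS)-7-{[tert-butyl(dimethyl)silyl]oxy}-4-methyl-1,3,3a,4,7,7a-hexahydro-4,7-ethano-2-benzofuran-1-ol (lactol)
Conditions: iBu2AlH, CH2Cl2, −78 °C
Reagents that add atoms: none
Why: Partial hydride reduction of a lactone stops at the tetrahedral aluminium hemiacetal at low temperature; the silyl ether keeps the β-oxygenated carbonyl from retro-aldol opening of the cage.

**Step 5**
Reactants: 7 lactol
Product: 8 [(1R,2R,3S,4R)-4-{[tert-butyl(dimethyl)silyl]oxy}-3-ethenyl-1-methylbicyclo[2.2.2]oct-5-en-2-yl]methanol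
Conditions: Ph3PCH3Br, KOtBu, THF, 0 °C → rt
Reagents that add atoms: methyltriphenylphosphonium bromide (C[P+](c1ccccc1)(c1ccccc1)c1ccccc1.[Br-])
Why: Wittig methylenation of the open hydroxy aldehyde form of the lactol should give the endo vinyl group on C3 (C2=C1) and free the C15 hydroxymethyl group on C4 without touching either stereocentre.

**Step 6**
Reactants: 8 primary alcohol
Product: 9 [(1R,2R,3S,4R)-4-{[tert-butyl(dimethyl)silyl]oxy}-3-ethenyl-1-methylbicyclo[2.2.2]oct-5-en-2-yl]methyl 4-methylbenzenesulfonate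
Conditions: TsCl, pyridine, 4-(dimethylamino)pyridine (cat.), CH2Cl2, 0 °C → rt
Reagents that add atoms: 4-methylbenzenesulfonyl chloride (Cc1ccc(cc1)S(=O)(=O)Cl)
Why: Sulfonylation of the primary alcohol activates C15 for hydride displacement.

**Step 7**
Reactants: 9 tosylate
Product: 10 tert-butyl{[(1R,4R,5R,6S)-6-ethenyl-4,5-dimethylbicyclo[2.2.2]oct-2-en-1-yl]oxy}dimethylsilane
Conditions: LiEt3BH, THF, 0 → 50 °C
Reagents that add atoms: none
Why: SN2 displacement of a primary sulfonate by the strongly nucleophilic triethylborohydride, which tolerates β-branching, should turn C15 into the endo C4 methyl group.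

**Step 8**
Reactants: 10 silyl ether
Product: 11 (1R,4R,5R,6S)-6-ethenyl-4,5-dimethylbicyclo[2.2.2]oct-2-en-1-ol (C8 bridgehead OH, C5 bridgehead methyl, endo vinyl on C3, endo methyl on C4)
Conditions: Bu4NF, THF, 50 °C
Reagents that add atoms: none
Why: Fluoride cleaves the bridgehead silyl ether now that no carbonyl is left β to C8 and retro-aldol opening is no longer possible.

**Step 9**
Reactants: 11 bridgehead alcohol
Product: 14 (4R,5S,10S)-8-[(trimethylsilyl)oxy]-11,12,13-trinoreremophila-2,8-diene (cis-fused), via bridgehead potassium alkoxide 12 (not isolated), via potassium enolate 13 (not isolated)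
Conditions: KH, 18-crown-6 (1,4,7,10,13,16-hexaoxacyclooctadecane), THF, 0 °C → rt; then Me3SiCl, Et3N, −78 °C
Reagents that add atoms: trimethylsilyl chloride (C[Si](C)(C)Cl)
Why: KH with the crown ether gives the bridgehead potassium alkoxide 12, whose charge weakens the adjacent C3–C8 bond and drives the [3,3] sigmatropic shift of the 1,5-diene C1=C2–C3–C8(O)–C9=C10. The closest known reaction type is the alkoxide-accelerated (anionic) oxy-Cope rearrangement of endo-vinyl bicyclo[2.2.2]octenols to cis-fused decalinones. Ring A (six-membered, C1–C5 and C10) closes by C1–C10 bond formation through a boat-shaped six-centre transition state held by the cage, while the cage opens at C3–C8 and leaves ring B as the C8 enolate 13. The only new stereocentre, C10, is set by the cage: C1 can reach C10 only on the face of C9=C10 turned toward the C3–C4 bridge, so H10 ends cis to the C5 methyl and C4 and C5 are untouched. The step needs an endo vinyl group and a regiodefined enolate; the first is secured by the endo Diels–Alder adduct, the second by silylating 13 at −78 °C so that the C8–C9 enol ether carries the regiochemistry forward.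

**Step 10**
Reactants: 14 silyl enol ether
Product: 15 (4R,5S)-11,12,13-trinoreremophila-2,9-dien-8-one
Conditions: Pd(OAc)2 (1.05 equiv), MeCN, rt
Reagents that add atoms: none
Why: Saegusa–Ito oxidation: the divalent palladium enolate formed at C9 loses H10 by β-hydride elimination, so the C9=C10 enone should form only on the side fixed by the enol ether, and the C10 stereocentre is removed as planned.

**Step 11**
Reactants: 15 enone
Product: 17 (3S,4S,5S)-3-hydroxy-11,12,13-trinoreremophila-1,9-dien-8-one, via 2,3-epoxy enone 16 (not isolated)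
Conditions: mCPBA, NaHCO3, CH2Cl2, 0 °C; aqueous Na2SO3 wash; then 1,8-diazabicyclo[5.4.0]undec-7-ene (0.2 equiv), CH2Cl2, 0 °C
Reagents that add atoms: 3-chloroperoxybenzoic acid (OOC(=O)c1cccc(Cl)c1)
Why: The peracid epoxidises the isolated C2=C3 alkene (the enone alkene is electron-poor) on the face anti to the axial C5 methyl and the C4 methyl, which sets C3; the amidine then removes a C1 proton γ to the ketone and the dienolate opens the epoxide at C2 (vinylogous E1cB isomerisation of an epoxide to an allylic alcohol), giving C1=C2 and the C3 hydroxyl with C3 unchanged.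

**Step 12**
Reactants: 17 hydroxy dienone
Product: 18 (3S,4S,5S)-3-{[tert-butyl(dimethyl)silyl]oxy}-11,12,13-trinoreremophila-1,9-dien-8-one
Conditions: TBSCl, imidazole, DMF, rt
Reagents that add atoms: tert-butyldimethylsilyl chloride (CC(C)(C)[Si](C)(C)Cl)
Why: Silylation protects the allylic C3 hydroxyl against the strong base, oxidant and organometallic reagent used at C7.

**Step 13**
Reactants: 18 silyl-protected dienone
Product: 21 (3S,4S,5S,7RS)-3-{[tert-butyl(dimethyl)silyl]oxy}-7-hydroxy-8,8-dimethoxy-11,12,13-trinoreremophila-1,9-diene, via potassium dienolate 19 (not isolated), via 8-methoxy triene 20 (not isolated)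
Conditions: KN(SiMe3)2, 18-crown-6, THF, −78 °C; MeOSO2CF3, −78 °C; then mCPBA, NaHCO3, MeOH/CH2Cl2, −40 → 0 °C
Reagents that add atoms: methyl trifluoromethanesulfonate (COS(=O)(=O)C(F)(F)F); 3-chloroperoxybenzoic acid (OOC(=O)c1cccc(Cl)c1); methanol (CO)
Why: Kinetic deprotonation at C7 gives the cross-conjugated dienolate, whose crown-separated potassium salt should be methylated on oxygen by the hard triflate; the electron-rich C7=C8 enol ether is then epoxidised in preference to the other alkenes and methanol opens the methoxy epoxide at C8 (Rubottom-type oxidation run in methanol), giving the α-hydroxy dimethyl ketal, whose C7 configuration does not matter.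

**Step 14**
Reactants: 21 hydroxy ketal
Product: 22 (3S,4S,5S)-3-{[tert-butyl(dimethyl)silyl]oxy}-8,8-dimethoxy-11,12,13-trinoreremophila-1,9-dien-7-one
Conditions: 1,1,1-triacetoxy-1,1-dihydro-1,2-benziodoxol-3(1H)-one (DMP), pyridine, CH2Cl2, 0 °C → rt
Reagents that add atoms: none
Why: Buffered periodinane oxidation of the secondary alcohol gives the C7 ketone; because C8 is locked as a ketal, the 7,8-dicarbonyl unit cannot collapse to the C6=C7 enol (diosphenol) that a free dione would form, so C7 stays electrophilic.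

**Step 15**
Reactants: 23 2-bromoprop-2-en-1-ol
Product: 24 2-bromo-3-[(2-methoxypropan-2-yl)oxy]prop-1-ene
Conditions: 2-methoxypropene, pyridinium 4-methylbenzenesulfonate (cat.), CH2Cl2, 0 °C
Reagents that add atoms: 2-methoxypropene (COC(C)=C)
Why: Acid-catalysed addition of the alcohol to the enol ether gives a mixed ketal that is stable to organolithium reagents and is cleaved by the same mild aqueous acid that will unmask C8.

**Step 16**
Reactants: 22 keto ketal; 24 protected 2-bromoallyl alcohol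
Product: 28 (3S,4S,5S,7S)-3-{[tert-butyl(dimethyl)silyl]oxy}-7,12-dihydroxyeremophila-1,9,11(13)-trien-8-one, via alkenyllithium 25 (not isolated), via alkenylcerium dichloride 26 (not isolated), via ketal adduct 27 (not isolated)
Conditions: 24, t-BuLi (2 equiv), Et2O, −78 °C; CeCl3, THF, −78 °C; 22, −78 °C; then AcOH/THF/H2O, rt
Reagents that add atoms: water (O)
Why: Bromine–lithium exchange and transmetalation give a weakly basic alkenylcerium reagent that should add 1,2 to the C7 ketone from the equatorial direction anti to the axial C5 methyl, placing C11 trans and the new hydroxyl cis to C14 (7S); aqueous acetic acid then hydrolyses the dienyl ketal to the C8 ketone and removes the mixed ketal on O12 while the secondary silyl ether stays.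

**Step 17**
Reactants: 28 diol
Product: 29 (3S,4S,5S,7S)-12-acetoxy-3-{[tert-butyl(dimethyl)silyl]oxy}-7-hydroxyeremophila-1,9,11(13)-trien-8-one
Conditions: Ac2O, pyridine, CH2Cl2, 0 °C
Reagents that add atoms: acetic anhydride (CC(=O)OC(C)=O)
Why: Acetylation takes the primary allylic hydroxyl only, the tertiary α-ketol hydroxyl being too hindered to react under these conditions.

**Step 18**
Reactants: 29 acetate
Product: 30 (3S,4S,5S,7S)-12-acetoxy-3,7-dihydroxyeremophila-1,9,11(13)-trien-8-one
Conditions: HF·pyridine, pyridine, THF, 0 °C → rt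
Reagents that add atoms: none
Why: Buffered fluoride cleaves the secondary silyl ether and should leave the acetate, the tertiary alcohol and the dienone intact.

**Step 19**
Reactants: 31 (R)-2-methylbutanoic acid
Product: 32 (R)-2-methylbutan-1-ol
Conditions: LiAlH4, Et2O, 0 °C → rt
Reagents that add atoms: none
Why: Hydride reduction of the acid to the primary alcohol does not involve the stereocentre.

**Step 20**
Reactants: 32 (R)-2-methylbutan-1-ol
Product: 34 (2E,4R)-2,4-dimethylhex-2-enal, via (R)-2-methylbutanal 33 (not isolated)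
Conditions: DMP, NaHCO3, CH2Cl2, 0 °C → rt; then Ph3P=C(CH3)CHO, 40 °C
Reagents that add atoms: 2-(triphenylphosphoranylidene)propanal (CC(C=O)=P(c1ccccc1)(c1ccccc1)c1ccccc1)
Why: The configurationally labile α-branched aldehyde is made under non-basic conditions and trapped in the same flask by a stabilised formyl ylide, whose Wittig reaction should give the E trisubstituted enal.

**Step 21**
Reactants: 34 enal
Product: 35 ethyl (2E,4E,6R)-4,6-dimethylocta-2,4-dienoate
Conditions: Ph3P=CHCO2Et, toluene, 80 °C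
Reagents that add atoms: ethyl (triphenylphosphoranylidene)acetate (CCOC(=O)C=P(c1ccccc1)(c1ccccc1)c1ccccc1)
Why: Wittig reaction of the enal with an ester-stabilised ylide should give the E disubstituted alkene under base-free conditions.

**Step 22**
Reactants: 35 dienoate ester
Product: 36 (2E,4E,6R)-4,6-dimethylocta-2,4-dienoic acid
Conditions: LiOH, THF/MeOH/H2O, rt; then aqueous HCl to pH 3
Reagents that add atoms: lithium hydroxide ([Li+].[OH-])
Why: Saponification of the ethyl ester; the remote C6 stereocentre is not acidic under these conditions.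

**Step 23**
Reactants: 30 C3 alcohol; 36 dienoic acid
Product: 37 (3S,4S,5S,7S)-12-acetoxy-7-hydroxy-8-oxoeremophila-1,9,11(13)-trien-3-yl (2E,4E,6R)-4,6-dimethylocta-2,4-dienoate (CNP0160850.1)
Conditions: N,N′-dicyclohexylcarbodiimide, 4-(dimethylamino)pyridine (cat.), CH2Cl2, 0 °C → rt
Reagents that add atoms: none
Why: Steglich esterification acylates the only reactive hydroxyl, the secondary C3–OH, with retention, the tertiary C7–OH being inert.

**Compound list**

1 | 4-methylanisole | COc1ccc(C)cc1 | starting material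
2 | 1-methoxy-4-methylcyclohexa-1,4-diene | COC1=CCC(C)=CC1 | intermediate
3 | 4-methylcyclohex-3-en-1-one | CC1=CCC(=O)CC1 | intermediate
4 | tert-butyl(dimethyl)[(4-methylcyclohexa-1,3-dien-1-yl)oxy]silane | CC1=CC=C(O[Si](C)(C)C(C)(C)C)CC1 | intermediate
5 | furan-2(5H)-one | O=C1OCC=C1 | starting material
6 | (3aR,4R,7R,7aS)-7-{[tert-butyl(dimethyl)silyl]oxy}-4-methyl-3a,4,7,7a-tetrahydro-4,7-ethano-2-benzofuran-1(3H)-one | CC(C)(C)[Si](C)(C)O[C@]12CC[C@](C)(C=C1)[C@@H]3COC(=O)[C@H]23 | intermediate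
7 | (1RS,3aR,4R,7R,7aS)-7-{[tert-butyl(dimethyl)silyl]oxy}-4-methyl-1,3,3a,4,7,7a-hexahydro-4,7-ethano-2-benzofuran-1-ol | CC(C)(C)[Si](C)(C)O[C@]12CC[C@](C)(C=C1)[C@@H]3COC(O)[C@H]23 | intermediate
8 | [(1R,2R,3S,4R)-4-{[tert-butyl(dimethyl)silyl]oxy}-3-ethenyl-1-methylbicyclo[2.2.2]oct-5-en-2-yl]methanol | CC(C)(C)[Si](C)(C)O[C@]12CC[C@](C)(C=C1)[C@H](CO)[C@@H]2C=C | intermediate
9 | [(1R,2R,3S,4R)-4-{[tert-butyl(dimethyl)silyl]oxy}-3-ethenyl-1-methylbicyclo[2.2.2]oct-5-en-2-yl]methyl 4-methylbenzenesulfonate | CC(C)(C)[Si](C)(C)O[C@]12CC[C@](C)(C=C1)[C@H](COS(=O)(=O)c3ccc(C)cc3)[C@@H]2C=C | intermediate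
10 | tert-butyl{[(1R,4R,5R,6S)-6-ethenyl-4,5-dimethylbicyclo[2.2.2]oct-2-en-1-yl]oxy}dimethylsilane | CC(C)(C)[Si](C)(C)O[C@]12CC[C@](C)(C=C1)[C@H](C)[C@@H]2C=C | intermediate
11 | (1R,4R,5R,6S)-6-ethenyl-4,5-dimethylbicyclo[2.2.2]oct-2-en-1-ol | O[C@]12CC[C@](C)(C=C1)[C@H](C)[C@@H]2C=C | intermediate
12 | potassium (1R,4R,5R,6S)-6-ethenyl-4,5-dimethylbicyclo[2.2.2]oct-2-en-1-olate | [K+].[O-][C@]12CC[C@](C)(C=C1)[C@H](C)[C@@H]2C=C | intermediate
13 | potassium (4R,5S,10S)-11,12,13-trinoreremophila-2,8-dien-8-olate | [K+].[O-]C1=C[C@@H]2CC=C[C@@H](C)[C@]2(C)CC1 | intermediate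
14 | (4R,5S,10S)-8-[(trimethylsilyl)oxy]-11,12,13-trinoreremophila-2,8-diene | C[Si](C)(C)OC1=C[C@@H]2CC=C[C@@H](C)[C@]2(C)CC1 | intermediate
15 | (4R,5S)-11,12,13-trinoreremophila-2,9-dien-8-one | O=C1CC[C@]2(C)C(=C1)CC=C[C@H]2C | intermediate
16 | (2S,3R,4S,5S)-2,3-epoxy-11,12,13-trinoreremophil-9-en-8-one | O=C1CC[C@]2(C)C(=C1)C[C@@H]3O[C@@H]3[C@H]2C | intermediate
17 | (3S,4S,5S)-3-hydroxy-11,12,13-trinoreremophila-1,9-dien-8-one | O=C1CC[C@]2(C)C(=C1)C=C[C@H](O)[C@H]2C | intermediate
18 | (3S,4S,5S)-3-{[tert-butyl(dimethyl)silyl]oxy}-11,12,13-trinoreremophila-1,9-dien-8-one | O=C1CC[C@]2(C)C(=C1)C=C[C@H](O[Si](C)(C)C(C)(C)C)[C@H]2C | intermediate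
19 | potassium (3S,4S,5S)-3-{[tert-butyl(dimethyl)silyl]oxy}-11,12,13-trinoreremophila-1,7,9-trien-8-olate | [K+].[O-]C1=CC[C@]2(C)C(=C1)C=C[C@H](O[Si](C)(C)C(C)(C)C)[C@H]2C | intermediate
20 | (3S,4S,5S)-3-{[tert-butyl(dimethyl)silyl]oxy}-8-methoxy-11,12,13-trinoreremophila-1,7,9-triene | COC1=CC[C@]2(C)C(=C1)C=C[C@H](O[Si](C)(C)C(C)(C)C)[C@H]2C | intermediate
21 | (3S,4S,5S,7RS)-3-{[tert-butyl(dimethyl)silyl]oxy}-7-hydroxy-8,8-dimethoxy-11,12,13-trinoreremophila-1,9-diene | OC1C[C@]2(C)C(=CC1(OC)OC)C=C[C@H](O[Si](C)(C)C(C)(C)C)[C@H]2C | intermediate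
22 | (3S,4S,5S)-3-{[tert-butyl(dimethyl)silyl]oxy}-8,8-dimethoxy-11,12,13-trinoreremophila-1,9-dien-7-one | O=C1C[C@]2(C)C(=CC1(OC)OC)C=C[C@H](O[Si](C)(C)C(C)(C)C)[C@H]2C | intermediate
23 | 2-bromoprop-2-en-1-ol | C=C(Br)CO | starting material
24 | 2-bromo-3-[(2-methoxypropan-2-yl)oxy]prop-1-ene | C=C(Br)COC(C)(C)OC | intermediate
25 | {3-[(2-methoxypropan-2-yl)oxy]prop-1-en-2-yl}lithium | [Li]C(=C)COC(C)(C)OC | intermediate
26 | dichloro{3-[(2-methoxypropan-2-yl)oxy]prop-1-en-2-yl}cerium | C=C(COC(C)(C)OC)[Ce](Cl)Cl | intermediate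
27 | (3S,4S,5S,7S)-3-{[tert-butyl(dimethyl)silyl]oxy}-8,8-dimethoxy-12-[(2-methoxypropan-2-yl)oxy]eremophila-1,9,11(13)-trien-7-ol | C=C(COC(C)(C)OC)[C@@]1(O)C[C@]2(C)C(=CC1(OC)OC)C=C[C@H](O[Si](C)(C)C(C)(C)C)[C@H]2C | intermediate
28 | (3S,4S,5S,7S)-3-{[tert-butyl(dimethyl)silyl]oxy}-7,12-dihydroxyeremophila-1,9,11(13)-trien-8-one | C=C(CO)[C@@]1(O)C[C@]2(C)C(=CC1=O)C=C[C@H](O[Si](C)(C)C(C)(C)C)[C@H]2C | intermediate
29 | (3S,4S,5S,7S)-12-acetoxy-3-{[tert-butyl(dimethyl)silyl]oxy}-7-hydroxyeremophila-1,9,11(13)-trien-8-one | C=C(COC(C)=O)[C@@]1(O)C[C@]2(C)C(=CC1=O)C=C[C@H](O[Si](C)(C)C(C)(C)C)[C@H]2C | intermediate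
30 | (3S,4S,5S,7S)-12-acetoxy-3,7-dihydroxyeremophila-1,9,11(13)-trien-8-one | C=C(COC(C)=O)[C@@]1(O)C[C@]2(C)C(=CC1=O)C=C[C@H](O)[C@H]2C | intermediate
31 | (R)-2-methylbutanoic acid | CC[C@@H](C)C(=O)O | starting material
32 | (R)-2-methylbutan-1-ol | CC[C@@H](C)CO | intermediate
33 | (R)-2-methylbutanal | CC[C@@H](C)C=O | intermediate
34 | (2E,4R)-2,4-dimethylhex-2-enal | CC[C@@H](C)/C=C(\C)C=O | intermediate
35 | ethyl (2E,4E,6R)-4,6-dimethylocta-2,4-dienoate | CCOC(=O)/C=C/C(C)=C/[C@H](C)CC | intermediate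
36 | (2E,4E,6R)-4,6-dimethylocta-2,4-dienoic acid | OC(=O)/C=C/C(C)=C/[C@H](C)CC | intermediate
37 | (3S,4S,5S,7S)-12-acetoxy-7-hydroxy-8-oxoeremophila-1,9,11(13)-trien-3-yl (2E,4E,6R)-4,6-dimethylocta-2,4-dienoate | C=C(COC(C)=O)[C@@]1(O)C[C@]2(C)C(=CC1=O)C=C[C@H](OC(=O)/C=C/C(C)=C/[C@H](C)CC)[C@H]2C | target

**Count**

Total steps: 23. Longest linear sequence: 18 steps (steps 1–14, 16–18 and 23).

**Steps most likely to fail**

Step 3. The strongly acidic catalyst may protodesilylate diene 4, the reaction may go stepwise (Mukaiyama–Michael addition without ring closure), or the small lactone may be bound with weak facial discrimination, so enantiopurity or conversion could be poor. The fallback sets out from 4 and returns at 6. Diene 4 is heated in toluene with (5S)-5-{[(1S,2R,5S)-5-methyl-2-(propan-2-yl)cyclohexyl]oxy}furan-2(5H)-one (O=C1C=C[C@@H](O[C@H]2C[C@@H](C)CC[C@@H]2C(C)C)O1), a chiral-auxiliary dienophile that reacts endo and anti to its alkoxy group without a catalyst, to give the menthyloxy lactone F1. Aqueous CF3CO2H hydrolyses the acetal to the hydroxy lactone F2, which is in equilibrium with its aldehyde acid. NaBH4 reduction of that aldehyde and acidification close the lactone again and give 6.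

Step 13. Methylation of dienolate 19 may occur on C7 instead of oxygen, or the peracid may attack the remaining diene of 20. The fallback sets out from 18 and returns at 21. The lithium dienolate of 18 (LiN(SiMe3)2, THF, −78 °C) is trapped with Me3SiCl, which reacts on oxygen only, to give the silyl dienol ether F3. Rubottom oxidation (mCPBA, NaHCO3) with silyl transfer gives the 7-trimethylsilyloxy ketone F4. Aprotic ketalisation of the C8 carbonyl (Me3SiOMe, cat. Me3SiOSO2CF3, CH2Cl2, −78 °C) gives the silyloxy ketal F5, and K2CO3 in MeOH removes the silyl group to give 21.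

Step 16. The hindered, oxygen-bearing alkenyl group may transfer slowly, so that enolisation of 22 toward C6 competes, and the adjacent ketal may weaken the preference for attack anti to the C5 methyl. The fallback sets out from 22 and returns at 28. The smaller reagent from H2C=C(CH3)MgBr and CeCl3 is added to 22 to give the isopropenyl ketal adduct F6. Aqueous AcOH unmasks the C8 ketone to give the isopropenyl ketol F7. SeO2 (cat.) with t-BuOOH then hydroxylates the allylic methyl group of the 1,1-disubstituted alkene to give 28.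

**Further compounds**

F1 | step 3 | (3S,3aR,4R,7R,7aS)-7-{[tert-butyl(dimethyl)silyl]oxy}-4-methyl-3-{[(1S,2R,5S)-5-methyl-2-(propan-2-yl)cyclohexyl]oxy}-3a,4,7,7a-tetrahydro-4,7-ethano-2-benzofuran-1(3H)-one | CC(C)(C)[Si](C)(C)O[C@]12CC[C@](C)(C=C1)[C@@H]3[C@@H](O[C@H]4C[C@@H](C)CC[C@@H]4C(C)C)OC(=O)[C@H]23
F2 | step 3 | (3RS,3aR,4R,7R,7aS)-7-{[tert-butyl(dimethyl)silyl]oxy}-3-hydroxy-4-methyl-3a,4,7,7a-tetrahydro-4,7-ethano-2-benzofuran-1(3H)-one | CC(C)(C)[Si](C)(C)O[C@]12CC[C@](C)(C=C1)[C@@H]3C(O)OC(=O)[C@H]23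
F3 | step 13 | (3S,4S,5S)-3-{[tert-butyl(dimethyl)silyl]oxy}-8-[(trimethylsilyl)oxy]-11,12,13-trinoreremophila-1,7,9-triene | C[Si](C)(C)OC1=CC[C@]2(C)C(=C1)C=C[C@H](O[Si](C)(C)C(C)(C)C)[C@H]2C
F4 | step 13 | (3S,4S,5S,7RS)-3-{[tert-butyl(dimethyl)silyl]oxy}-7-[(trimethylsilyl)oxy]-11,12,13-trinoreremophila-1,9-dien-8-one | C[Si](C)(C)OC1C[C@]2(C)C(=CC1=O)C=C[C@H](O[Si](C)(C)C(C)(C)C)[C@H]2C
F5 | step 13 | (3S,4S,5S,7RS)-3-{[tert-butyl(dimethyl)silyl]oxy}-8,8-dimethoxy-7-[(trimethylsilyl)oxy]-11,12,13-trinoreremophila-1,9-diene | C[Si](C)(C)OC1C[C@]2(C)C(=CC1(OC)OC)C=C[C@H](O[Si](C)(C)C(C)(C)C)[C@H]2C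
F6 | step 16 | (3S,4S,5S,7S)-3-{[tert-butyl(dimethyl)silyl]oxy}-8,8-dimethoxyeremophila-1,9,11(13)-trien-7-ol | C=C(C)[C@@]1(O)C[C@]2(C)C(=CC1(OC)OC)C=C[C@H](O[Si](C)(C)C(C)(C)C)[C@H]2C
F7 | step 16 | (3S,4S,5S,7S)-3-{[tert-butyl(dimethyl)silyl]oxy}-7-hydroxyeremophila-1,9,11(13)-trien-8-one | C=C(C)[C@@]1(O)C[C@]2(C)C(=CC1=O)C=C[C@H](O[Si](C)(C)C(C)(C)C)[C@H]2C
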